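## The problem

The target is a cyclohexene (numbered C1 quaternary, C2, C3, C4, C5, C6) with its only ring alkene between C4 and C5 and a methyl group on C4. C6 carries a 5,7-dimethoxycoumarin through its C8. C1 carries a methyl group and an (E)-styryl arm (Ca=Cb) that ends at C8 of a second 5,7-dimethoxycoumarin.

Two adjacent stereocentres must be set, (R) at C1 and (R) at C6. On the cyclohexene the C6 aryl group is cis to the styryl arm and trans to the C1 methyl group. C1 is quaternary and cannot be corrected later. C6 is a benzylic and allylic methine and should not meet strong acid or base once the C4–C5 alkene exists.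

Neither centre carries a heteroatom handle, so the relative configuration is best set in a small rigid ring where the C6 substituent can direct attack at C1. Both coumarins are electron-rich arenes flanked on both sides at C8, so every bond to C8 is hindered. Their lactones do not tolerate alkoxides, hydride reagents, alkyllithiums or Grignard reagents.

The enabling feature is the four-carbon chain C5–C6–C1–Ca. Joined by a C5=Ca double bond it is a cyclobutene holding both stereocentres. Metathetic opening hands C5 to an isopropenyl group on the C2–C3 tether, closing the six-membered ring as the C4–C5 alkene, and leaves Ca as a vinyl group on C1 for arylation.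

## Retrosynthesis

**Styryl arm.** Target 19 is cut between C8 of the left-hand coumarin and Cb, giving 8-iodo-5,7-dimethoxycoumarin 2 and vinylcyclohexene 18. Cutting Ca=Cb instead would need a neopentyl aldehyde at C1 that the route never passes through. The Heck cut uses the vinyl group exactly as the ring rearrangement leaves it. Because C1 is quaternary, β-hydrogens exist only on the benzylic side, so only the (E)-styrene can form. The forward reaction must insert a di-ortho-substituted arylpalladium into a vinyl group next to a quaternary carbon. Iodide 2 also supplies the other coumarin, so both halves come from one intermediate.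

**Cyclohexene.** In 18 the C4=C5 bond is cut and C5 is reconnected to Ca, giving cyclobutene 17 with an isopropenyl-terminated tether. Closing an acyclic diene would require the vicinal quaternary and tertiary centres to be set without a ring. A [4+2] approach would leave the endo/exo relation weakly controlled. The cyclobutene stores both centres on a rigid ring and pays for the six-membered ring with its strain. The forward step must open the cyclobutene with ruthenium on C5 and close onto the 1,1-disubstituted alkene.

**Cyclobutene and side-chain alkene.** The CH=CH unit of 17 is traced to a ketone at Ca: 17 from methyl ketone 16 (methylenation), 16 from alkenyl triflate 14 (triflate to hydrogen), 14 from cyclobutanone 13. With the ketone on Ca, its neighbours are the quaternary C1 and the CH2 group C5, so enolisation can go only one way. A ketone at that position is also what a ketene-type [2+2] delivers. The side-chain ketone of 13 is carried as its silyl enol ether so that only the ring ketone is triflated.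

**Quaternary centre.** Compound 13 is cut between C1 and the first tether carbon, giving enol silane 11 and methyl vinyl ketone 12 (Mukaiyama–Michael addition). Placing the whole side chain on the ketene component instead has two weaknesses:
- A keteniminium ion with a 1,1-disubstituted alkene two carbons from its α-carbon is set up for intramolecular [2+2] (the bicyclo[2.1.1]hexanone mode).
- Nothing would decide which α-substituent ends cis to the aryl group.

Adding the chain afterwards to the planar C1 of 11 removes both problems. The electrophile enters anti to the C6 aryl group, which leaves the methyl group cis to the aryl group on the four-membered ring. An enone is preferred to a homoallylic halide because conjugate addition tolerates a hindered tetrasubstituted enol silane, whereas SN2 alkylation would compete with E2 to isoprene. The cost is one later methylenation.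

**Four-membered ring.** Enol silane 11 comes from ketone 10 by silylation under thermodynamic control. Ketone 10 is cut at C6–C1 and Ca–C5 into 8-vinylcoumarin 4 and the keteniminium ion from propanamide 7. The alkene terminus bonds to the iminium carbon and the benzylic carbon to the methyl-bearing carbon, giving the 2-methyl-3-aryl pattern. The C2-symmetric pyrrolidine controls C6, the only centre that matters here, since the methyl-bearing carbon is planarised in the next step. Dichloroketene would give the same ring only as a racemate.

**Simple pieces.** Amide 7 comes from propanoyl chloride 5 and (2R,5R)-2,5-dimethylpyrrolidine 6. Alkene 4 comes from iodide 2 and vinylboronate 3 (Suzuki–Miyaura). Iodide 2 comes from 5,7-dimethoxycoumarin 1.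

## Roads not taken

**Alternative 1:** carbene linchpin at C6. The C5–C6 ring bond and the C6–aryl bond are cut together. Forward, an alkenylpalladium from a Z-alkenyl iodide would insert a carbene generated at C6 from a tosylhydrazone. This closes the ring as an η3-allylpalladium over C6–C5–C4, and an arylboronic acid then couples at C6 to give A1.
- Merits: ring, C6 centre and aryl group arrive in one step; the aryl group comes late.
- Weak points: the terminating boronic acid has two ortho oxygen substituents, so transmetalation should be slow and protodeboronation a risk. The allyl unit has two termini, C6 and C4. The face of C6 is steered only by a quaternary centre whose methyl and alkynyl groups differ little in size. The quaternary centre must first be made enantiopure in an open chain, and the silylalkyne still has to become the (E)-styryl arm.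
- Comparison: this road is more convergent about C6. The chosen plan sets the relative configuration by anti attack on a rigid four-membered ring, where the size difference is large, and gets its arylation handle for nothing.

**Alternative 2:** Diels–Alder reaction of a coumarin-3-carboxylate with a silyl isoprene. C1–C2 and C5–C6 are cut. A copper bis(oxazoline) Lewis acid would activate the 3,4-alkene of the ester for a [4+2] reaction giving the cis-fused allylsilane A2. Protodesilylation would later move the alkene to C4–C5.
- Merits: one catalytic step sets both stereocentres with the cis relation enforced by the lactone. In this respect it is better than the chosen plan, which uses a stoichiometric auxiliary and a separate diastereoselective step.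
- Weak points: the dienophile is a trisubstituted, arene-conjugated enoate and should be reluctant. After the key step the lactone must be dismantled, the ester reduced to a methyl group at a neopentyl carbon, the lactone carbonyl turned into the styryl arm, and the right-hand coumarin rebuilt on the freed phenol.
- Comparison: the chosen plan carries both coumarins intact from the first step and needs no redox adjustment at the quaternary carbon.

**Alternative 3:** ester-tethered desymmetrising Heck cyclisation. The C6–aryl bond is cut. An iodoaryl ester of a 1,4-dimethylcyclohexa-2,5-diene-1-carboxylic acid would cyclise onto one of the two enantiotopic alkenes, and β-hydride elimination from C4 would give the cis-fused dienyl lactone A3.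
- Merits: this is the strongest competitor. Enantioselective Heck desymmetrisation of cyclohexadienes is well established, enantiocontrol is catalytic, the C1 methyl group is present from the start, and the tether guarantees the cis relation.
- Weak points: A3 is a conjugated diene, so the C2–C3 alkene must be hydrogenated selectively beside the trisubstituted one. The lactone carbonyl must become the styryl arm by a separate olefination, and the right-hand coumarin must be built on the phenol at the end.
- Comparison: the chosen plan sets against its stoichiometric (recoverable) auxiliary the absence of any selective diene reduction or late coumarin construction, and an E-selective arylation as the last step.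

Key step: step 10

Assumption: the (2R,5R) auxiliary is taken to give the (R) configuration at the aryl-bearing carbon of 10; if the sense proves opposite, the (2S,5S) amine (both enantiomers are commercial) is used and nothing else changes.

## Route

Step 1
Reactants: 1 5,7-dimethoxy-2H-chromen-2-one (5,7-dimethoxycoumarin)
Product: 2 8-iodo-5,7-dimethoxy-2H-chromen-2-one
Conditions: NIS, CF3CO2H (cat.), MeCN, 0 °C to rt
Reagents that add atoms: N-iodosuccinimide, O=C1CCC(=O)N1I
Why: Electrophilic aromatic iodination; C8, between the 7-methoxy group and the ring oxygen, should be the most activated position, and any 6-iodo isomer should be removable by crystallisation.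

Step 2
Reactants: 2 8-iodo-5,7-dimethoxy-2H-chromen-2-one; 3 2-ethenyl-4,4,5,5-tetramethyl-1,3,2-dioxaborolane
Product: 4 8-ethenyl-5,7-dimethoxy-2H-chromen-2-one
Conditions: PdCl2(dppf) (cat.), K2CO3, 1,4-dioxane/H2O, 80 °C
Reagents that add atoms: none
Why: Suzuki–Miyaura vinylation of an aryl iodide; the small vinyl group should transfer readily even to the di-ortho-substituted arylpalladium.

Step 3
Reactants: 5 propanoyl chloride; 6 (2R,5R)-2,5-dimethylpyrrolidine
Product: 7 1-[(2R,5R)-2,5-dimethylpyrrolidin-1-yl]propan-1-one
Conditions: Et3N, CH2Cl2, 0 °C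
Reagents that add atoms: none
Why: N-acylation of a secondary amine by an acid chloride; the amine stereocentres are not involved.

Step 4
Reactants: 7 1-[(2R,5R)-2,5-dimethylpyrrolidin-1-yl]propan-1-one; 4 8-ethenyl-5,7-dimethoxy-2H-chromen-2-one
Product: 10 8-[(1R)-2-methyl-3-oxocyclobutyl]-5,7-dimethoxy-2H-chromen-2-one (both epimers at the methyl-bearing carbon), via keteniminium triflate 8 (not isolated), via cyclobutaniminium triflate 9 (not isolated)
Conditions: Tf2O, 2,4,6-collidine, ClCH2CH2Cl, −20 °C to 60 °C; then aq. NaHCO3, rt
Reagents that add atoms: water, O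
Why: Keteniminium–alkene [2+2] cycloaddition followed by iminium hydrolysis; the alkene terminus bonds to the iminium carbon and the benzylic cation closes on the methyl-bearing carbon, giving the 2-methyl-3-aryl ring. The C2-symmetric pyrrolidine shields one face of the keteniminium ion and so sets the benzylic centre; the epimeric methyl-bearing carbon is planarised in step 5.

Step 5
Reactants: 10 8-[(1R)-2-methyl-3-oxocyclobutyl]-5,7-dimethoxy-2H-chromen-2-one
Product: 11 5,7-dimethoxy-8-[(1R)-2-methyl-3-[(trimethylsilyl)oxy]cyclobut-2-en-1-yl]-2H-chromen-2-one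
Conditions: Me3SiCl, NaI, Et3N, MeCN, rt
Reagents that add atoms: chlorotrimethylsilane, C[Si](C)(C)Cl
Why: Silyl enol ether formation under equilibrating conditions (Me3SiI formed in the flask) should favour the more substituted enol ether; both epimers of 10 converge and the benzylic centre is untouched.

Step 6
Reactants: 11 5,7-dimethoxy-8-[(1R)-2-methyl-3-[(trimethylsilyl)oxy]cyclobut-2-en-1-yl]-2H-chromen-2-one; 12 but-3-en-2-one
Product: 13 5,7-dimethoxy-8-[(1S,2S)-2-methyl-3-oxo-2-[3-[(trimethylsilyl)oxy]but-2-en-1-yl]cyclobutyl]-2H-chromen-2-one (enol ether E/Z mixture)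
Conditions: HNTf2 (cat.), CH2Cl2, −78 °C; Et3N quench
Reagents that add atoms: none
Why: Mukaiyama–Michael addition catalysed by Me3SiNTf2 formed in the flask; the enone adds to the planar enol carbon from the face opposite the neighbouring aryl group, which sets the quaternary centre with methyl cis to aryl. Silyl transfer leaves the side-chain ketone masked as its enol silane and the ring ketone free.

Step 7
Reactants: 13 5,7-dimethoxy-8-[(1S,2S)-2-methyl-3-oxo-2-[3-[(trimethylsilyl)oxy]but-2-en-1-yl]cyclobutyl]-2H-chromen-2-one
Product: 14 (3R,4S)-3-(5,7-dimethoxy-2-oxo-2H-chromen-8-yl)-4-methyl-4-[3-[(trimethylsilyl)oxy]but-2-en-1-yl]cyclobut-1-en-1-yl trifluoromethanesulfonate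
Conditions: KN(SiMe3)2, THF, −78 °C; PhNTf2, −78 to 0 °C
Reagents that add atoms: N-phenylbis(trifluoromethanesulfonimide), O=S(=O)(N(c1ccccc1)S(=O)(=O)C(F)(F)F)C(F)(F)F
Why: Enolate O-triflation; the ring ketone can enolise only toward its CH2 neighbour because the other α-carbon is quaternary, and the hindered amide base should leave the lactone and the enol silane alone.

Step 8
Reactants: 14 (3R,4S)-3-(5,7-dimethoxy-2-oxo-2H-chromen-8-yl)-4-methyl-4-[3-[(trimethylsilyl)oxy]but-2-en-1-yl]cyclobut-1-en-1-yl trifluoromethanesulfonate
Product: 16 5,7-dimethoxy-8-[(1R,4R)-4-methyl-4-(3-oxobutyl)cyclobut-2-en-1-yl]-2H-chromen-2-one, via cyclobutene silyl enol ether 15 (not isolated)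
Conditions: Pd(OAc)2 (cat.), PPh3, HCO2H, Et3N, DMF, 40 °C; then 0.5 M HCl, THF, 0 °C
Reagents that add atoms: none
Why: Palladium-catalysed formate reduction of an alkenyl triflate (oxidative addition to zerovalent palladium, formate-to-hydride exchange, reductive elimination) gives the cyclobutene; the mild acid work-up releases the methyl ketone. The low temperature guards against electrocyclic opening of the 3-arylcyclobutene.

Step 9
Reactants: 16 5,7-dimethoxy-8-[(1R,4R)-4-methyl-4-(3-oxobutyl)cyclobut-2-en-1-yl]-2H-chromen-2-one
Product: 17 5,7-dimethoxy-8-[(1R,4R)-4-methyl-4-(3-methylbut-3-en-1-yl)cyclobut-2-en-1-yl]-2H-chromen-2-one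
Conditions: Ph3PCH3Br, KOtBu, THF, 0 °C
Reagents that add atoms: methyltriphenylphosphonium bromide, C[P+](c1ccccc1)(c1ccccc1)c1ccccc1.[Br-]
Why: Wittig methylenation of an unhindered methyl ketone; at 0 °C the ylide should react with the ketone much faster than with the coumarin lactone.

Step 10
Reactants: 17 5,7-dimethoxy-8-[(1R,4R)-4-methyl-4-(3-methylbut-3-en-1-yl)cyclobut-2-en-1-yl]-2H-chromen-2-one
Product: 18 8-[(1R,6R)-6-ethenyl-3,6-dimethylcyclohex-2-en-1-yl]-5,7-dimethoxy-2H-chromen-2-one
Conditions: second-generation Grubbs catalyst (H2IMes)(PCy3)Cl2Ru=CHPh (5 mol %), ethylene (1 atm), CH2Cl2 (0.005 M), 40 °C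
Reagents that add atoms: none
Why: The ruthenium methylidene formed under ethylene adds to the strained cyclobutene with ruthenium on C5, the alkene carbon next to the tertiary C6 and not the quaternary C1, and cycloreversion opens the four-membered ring to a C5 alkylidene and a vinyl group on C1. The C5 alkylidene then adds across the 1,1-disubstituted alkene of the tether, and a second cycloreversion closes the ring as the trisubstituted C4–C5 alkene and returns the methylidene. The closest known reaction type is ring-rearrangement (ring-opening/ring-closing) metathesis of cyclobutenes with a tethered alkene. The cyclohexene is closed by ring-closing metathesis, and the overall isomerisation is driven by release of cyclobutene strain. No stereocentre is formed: C1 and C6 come unchanged from the cyclobutene and no bond to either is broken. The step needs closure from C5 (six-membered ring) and not from the carbon on C1 (five-membered ring); the neopentyl position next to the quaternary centre disfavours an alkylidene there, and ethylene lets any such species revert. Dilution and ethylene should suppress ring-opening oligomerisation, and the product's vinyl group on a quaternary carbon and trisubstituted ring alkene are poor substrates for further metathesis.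

Step 11
Reactants: 18 8-[(1R,6R)-6-ethenyl-3,6-dimethylcyclohex-2-en-1-yl]-5,7-dimethoxy-2H-chromen-2-one; 2 8-iodo-5,7-dimethoxy-2H-chromen-2-one
Product: 19 8-[(E)-2-[(1R,2R)-2-(5,7-dimethoxy-2-oxo-2H-chromen-8-yl)-1,4-dimethylcyclohex-3-en-1-yl]ethenyl]-5,7-dimethoxy-2H-chromen-2-one
Conditions: Pd(OAc)2 (cat.), P(o-tol)3, Et3N, DMF, 90 °C
Reagents that add atoms: none
Why: Heck reaction; the aryl group adds to the terminal carbon of the vinyl group, and because C1 is quaternary the only β-hydrogens are benzylic, so syn elimination should give the (E)-styrene alone. Heck coupling of this iodide class with vinyl groups on fully substituted carbons is a known reaction type.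

## Compound list

1 | 5,7-dimethoxy-2H-chromen-2-one | COc1cc(OC)c2ccc(=O)oc2c1 | starting material
2 | 8-iodo-5,7-dimethoxy-2H-chromen-2-one | COc1cc(OC)c2ccc(=O)oc2c1I | intermediate
3 | 2-ethenyl-4,4,5,5-tetramethyl-1,3,2-dioxaborolane | C=CB1OC(C)(C)C(C)(C)O1 | starting material
4 | 8-ethenyl-5,7-dimethoxy-2H-chromen-2-one | COc1cc(OC)c2ccc(=O)oc2c1C=C | intermediate
5 | propanoyl chloride | CCC(=O)Cl | starting material
6 | (2R,5R)-2,5-dimethylpyrrolidine | N1[C@H](C)CC[C@H]1C | starting material
7 | 1-[(2R,5R)-2,5-dimethylpyrrolidin-1-yl]propan-1-one | CCC(=O)N1[C@H](C)CC[C@H]1C | intermediate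
8 | (2R,5R)-2,5-dimethyl-1-(prop-1-en-1-ylidene)pyrrolidin-1-ium trifluoromethanesulfonate | CC=C=[N+]1[C@H](C)CC[C@H]1C.[O-]S(=O)(=O)C(F)(F)F | intermediate (not isolated)
9 | (2R,5R)-1-[(3R)-3-(5,7-dimethoxy-2-oxo-2H-chromen-8-yl)-2-methylcyclobutylidene]-2,5-dimethylpyrrolidin-1-ium trifluoromethanesulfonate, methyl-bearing carbon unspecified | CC1C(=[N+]2[C@H](C)CC[C@H]2C)C[C@H]1c1c(OC)cc(OC)c2ccc(=O)oc12.[O-]S(=O)(=O)C(F)(F)F | intermediate (not isolated)
10 | 8-[(1R)-2-methyl-3-oxocyclobutyl]-5,7-dimethoxy-2H-chromen-2-one, both epimers at the methyl-bearing carbon | CC1C(=O)C[C@H]1c1c(OC)cc(OC)c2ccc(=O)oc12 | intermediate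
11 | 5,7-dimethoxy-8-[(1R)-2-methyl-3-[(trimethylsilyl)oxy]cyclobut-2-en-1-yl]-2H-chromen-2-one | CC1=C(O[Si](C)(C)C)C[C@H]1c1c(OC)cc(OC)c2ccc(=O)oc12 | intermediate
12 | but-3-en-2-one | CC(=O)C=C | starting material
13 | 5,7-dimethoxy-8-[(1S,2S)-2-methyl-3-oxo-2-[3-[(trimethylsilyl)oxy]but-2-en-1-yl]cyclobutyl]-2H-chromen-2-one, aryl cis to methyl, enol ether geometry unspecified | O=C1C[C@@H](c2c(OC)cc(OC)c3ccc(=O)oc23)[C@]1(C)CC=C(C)O[Si](C)(C)C | intermediate
14 | (3R,4S)-3-(5,7-dimethoxy-2-oxo-2H-chromen-8-yl)-4-methyl-4-[3-[(trimethylsilyl)oxy]but-2-en-1-yl]cyclobut-1-en-1-yl trifluoromethanesulfonate | FC(F)(F)S(=O)(=O)OC1=C[C@@H](c2c(OC)cc(OC)c3ccc(=O)oc23)[C@]1(C)CC=C(C)O[Si](C)(C)C | intermediate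
15 | 5,7-dimethoxy-8-[(1R,4R)-4-methyl-4-[3-[(trimethylsilyl)oxy]but-2-en-1-yl]cyclobut-2-en-1-yl]-2H-chromen-2-one | C1=C[C@@H](c2c(OC)cc(OC)c3ccc(=O)oc23)[C@]1(C)CC=C(C)O[Si](C)(C)C | intermediate (not isolated)
16 | 5,7-dimethoxy-8-[(1R,4R)-4-methyl-4-(3-oxobutyl)cyclobut-2-en-1-yl]-2H-chromen-2-one | C1=C[C@@H](c2c(OC)cc(OC)c3ccc(=O)oc23)[C@]1(C)CCC(C)=O | intermediate
17 | 5,7-dimethoxy-8-[(1R,4R)-4-methyl-4-(3-methylbut-3-en-1-yl)cyclobut-2-en-1-yl]-2H-chromen-2-one, aryl cis to methyl | C1=C[C@@H](c2c(OC)cc(OC)c3ccc(=O)oc23)[C@]1(C)CCC(C)=C | intermediate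
18 | 8-[(1R,6R)-6-ethenyl-3,6-dimethylcyclohex-2-en-1-yl]-5,7-dimethoxy-2H-chromen-2-one, aryl cis to ethenyl | C=C[C@@]1(C)CCC(C)=C[C@H]1c1c(OC)cc(OC)c2ccc(=O)oc12 | intermediate
19 | 8-[(E)-2-[(1R,2R)-2-(5,7-dimethoxy-2-oxo-2H-chromen-8-yl)-1,4-dimethylcyclohex-3-en-1-yl]ethenyl]-5,7-dimethoxy-2H-chromen-2-one | COc1cc(OC)c2ccc(=O)oc2c1/C=C/[C@@]1(C)CCC(C)=C[C@H]1c1c(OC)cc(OC)c2ccc(=O)oc12 | target

## Step count and least certain steps

Total steps: 11. Longest linear sequence: 10 steps (1, 2, 4, 5, 6, 7, 8, 9, 10, 11).

**Step 10 (key step).** The ring may open without productive closure, giving oligomers through the ring-opened alkylidene, or closure may start from the carbon on the quaternary side and give a five-membered ring. Fallback, from 17: the cascade is split into two separately controlled operations. First-generation Grubbs catalyst (PCy3)2Cl2Ru=CHPh under ethylene at room temperature cleaves only the strained alkene and gives the triene 8-[(3R,4R)-4-ethenyl-4,7-dimethylocta-1,7-dien-3-yl]-5,7-dimethoxy-2H-chromen-2-one F1. Ring-closing metathesis of F1 with the molybdenum alkylidene Mo(=CHCMe2Ph)(=N-2,6-iPr2C6H3)[OCMe(CF3)2]2, which loads on the less hindered vinyl group at the tertiary carbon and closes trisubstituted alkenes well, returns to 18.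

**Step 4.** Triflic species may polymerise the electron-rich styrene, the keteniminium ion may acylate the arene at C6, or the facial selectivity may be insufficient. Fallback, from 4: enantiocontrol is moved to a desymmetrisation. Dichloroketene (Cl3CCOCl, Zn/Cu couple, Et2O) adds to 4 to give racemic 8-(2,2-dichloro-3-oxocyclobutyl)-5,7-dimethoxy-2H-chromen-2-one F2. Zn in AcOH removes both chlorines to give the achiral 5,7-dimethoxy-8-(3-oxocyclobutyl)-2H-chromen-2-one F3. Enantioselective deprotonation with the chiral lithium amide LiN[CH(CH3)Ph]2 in the presence of Me3SiCl at −100 °C gives 5,7-dimethoxy-8-[(1R)-3-[(trimethylsilyl)oxy]cyclobut-2-en-1-yl]-2H-chromen-2-one F4. Fluoride-mediated methylation (MeI, Bu4N[Ph3SiF2]) returns to 10.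

**Step 5.** Silylation may go to the CH2 flank instead of the methyl-bearing carbon. Fallback, from 10: the side chain is added through the enol under acid catalysis, which favours the more substituted α-carbon. But-3-en-2-one with catalytic CF3SO3H in CH2Cl2 gives the diketone 5,7-dimethoxy-8-[(1S,2S)-2-methyl-3-oxo-2-(3-oxobutyl)cyclobutyl]-2H-chromen-2-one F5, again by attack anti to the aryl group. Me3SiOTf and Et3N at −20 °C then silylate the unstrained side-chain ketone in preference to the cyclobutanone, which returns to 13.

**Step 6.** Addition at the tetrasubstituted enol carbon may be slow, or the silyl group may be lost so that the two ketones are no longer distinguished. Fallback, from 11: the chain is introduced by SN2 alkylation instead of conjugate addition. The fluoride-generated enolate (Bu4N[Ph3SiF2], THF) is alkylated with 4-iodo-2-methylbut-1-ene, anti to the aryl group, to give 5,7-dimethoxy-8-[(1S,2S)-2-methyl-2-(3-methylbut-3-en-1-yl)-3-oxocyclobutyl]-2H-chromen-2-one F6. KN(SiMe3)2 and PhNTf2 give (3R,4S)-3-(5,7-dimethoxy-2-oxo-2H-chromen-8-yl)-4-methyl-4-(3-methylbut-3-en-1-yl)cyclobut-1-en-1-yl trifluoromethanesulfonate F7. Formate reduction (Pd(OAc)2, PPh3, HCO2H, Et3N) returns to 17. This sequence is shorter but exposes the enolate to E2 of the iodide, which is why it is not the first choice.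

**Step 11.** Migratory insertion of the hindered arylpalladium into the vinyl group next to the quaternary carbon may be slow, leading to catalyst decay or reduction of the iodide. Fallback, from 18: the C–C bond is made by transmetalation instead of insertion. Cross-metathesis with 3 using second-generation Hoveyda–Grubbs catalyst (H2IMes)Cl2Ru=CH(C6H4-2-OiPr) gives 8-[(1R,6R)-3,6-dimethyl-6-[(E)-2-(4,4,5,5-tetramethyl-1,3,2-dioxaborolan-2-yl)ethenyl]cyclohex-2-en-1-yl]-5,7-dimethoxy-2H-chromen-2-one F8. Suzuki–Miyaura coupling of F8 with 2 (PdCl2(dppf), K2CO3, dioxane/H2O) returns to 19.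

## Further compounds

F1 | step 10 | 8-[(3R,4R)-4-ethenyl-4,7-dimethylocta-1,7-dien-3-yl]-5,7-dimethoxy-2H-chromen-2-one | C=C[C@@H](c1c(OC)cc(OC)c2ccc(=O)oc12)[C@](C=C)(C)CCC(C)=C
F2 | step 4 | 8-(2,2-dichloro-3-oxocyclobutyl)-5,7-dimethoxy-2H-chromen-2-one (racemic) | O=C1CC(c2c(OC)cc(OC)c3ccc(=O)oc23)C1(Cl)Cl
F3 | step 4 | 5,7-dimethoxy-8-(3-oxocyclobutyl)-2H-chromen-2-one | O=C1CC(c2c(OC)cc(OC)c3ccc(=O)oc23)C1
F4 | step 4 | 5,7-dimethoxy-8-[(1R)-3-[(trimethylsilyl)oxy]cyclobut-2-en-1-yl]-2H-chromen-2-one | C1=C(O[Si](C)(C)C)C[C@H]1c1c(OC)cc(OC)c2ccc(=O)oc12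
F5 | step 5 | 5,7-dimethoxy-8-[(1S,2S)-2-methyl-3-oxo-2-(3-oxobutyl)cyclobutyl]-2H-chromen-2-one | O=C1C[C@@H](c2c(OC)cc(OC)c3ccc(=O)oc23)[C@]1(C)CCC(C)=O
F6 | step 6 | 5,7-dimethoxy-8-[(1S,2S)-2-methyl-2-(3-methylbut-3-en-1-yl)-3-oxocyclobutyl]-2H-chromen-2-one | O=C1C[C@@H](c2c(OC)cc(OC)c3ccc(=O)oc23)[C@]1(C)CCC(C)=C
F7 | step 6 | (3R,4S)-3-(5,7-dimethoxy-2-oxo-2H-chromen-8-yl)-4-methyl-4-(3-methylbut-3-en-1-yl)cyclobut-1-en-1-yl trifluoromethanesulfonate | FC(F)(F)S(=O)(=O)OC1=C[C@@H](c2c(OC)cc(OC)c3ccc(=O)oc23)[C@]1(C)CCC(C)=C
F8 | step 11 | 8-[(1R,6R)-3,6-dimethyl-6-[(E)-2-(4,4,5,5-tetramethyl-1,3,2-dioxaborolan-2-yl)ethenyl]cyclohex-2-en-1-yl]-5,7-dimethoxy-2H-chromen-2-one | CC1(C)OB(/C=C/[C@@]2(C)CCC(C)=C[C@H]2c2c(OC)cc(OC)c3ccc(=O)oc23)OC1(C)C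
A1 | alternative 1 | 5,7-dimethoxy-8-[(1R,6S)-3,6-dimethyl-6-[[tri(propan-2-yl)silyl]ethynyl]cyclohex-2-en-1-yl]-2H-chromen-2-one | CC(C)[Si](C#C[C@@]1(C)CCC(C)=C[C@H]1c1c(OC)cc(OC)c2ccc(=O)oc12)(C(C)C)C(C)C
A2 | alternative 2 | methyl 1,3-dimethoxy-9-methyl-6-oxo-10-(trimethylsilyl)-6a,7,10,10a-tetrahydrobenzo[c]chromene-6a-carboxylate, cis-fused | O=C2[C@@]1(C(=O)OC)CC=C(C)[C@H]([Si](C)(C)C)[C@H]1c3c(OC)cc(OC)cc3O2
A3 | alternative 3 | 1,3-dimethoxy-6a,9-dimethyl-6a,10a-dihydrobenzo[c]chromen-6-one, cis-fused | O=C2[C@@]1(C)C=CC(C)=C[C@H]1c3c(OC)cc(OC)cc3O2
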